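## Retrosynthetic overview

- **Feature:** the ether oxygen joins C8 of coumarin A (7-methoxy) to C8' of coumarin B (5',7'-dihydroxy). Each of these carbons lies between two oxygen-bearing ring carbons (C7 and C8a), so direct aryl–O coupling would have to build a tetra-ortho-substituted diaryl ether.
- **Consequence:** the benzene ring of B carries oxygen on C5', C7', C8' and C8a', so it is a 2-aryloxyphloroglucinol. It is built from an open chain: two carbons from an aryloxyacetyl unit and four from an acetoacetate enol ether.
- **Disconnections (backwards):** O-benzyl; pyranone of B (Wittig/lactonisation, formylation); C6–C1 of a 6-aryloxy-5-oxo-3-benzyloxyhex-2-enoate (intramolecular Claisen, aromatisation); C4–C5 (γ-acylation of a dienolate); ArO–CH2 (SN2); pyranone of A (Wittig/lactonisation).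
- **Ring order:** pyranone of A (step 1), benzene ring of B (step 7), pyranone of B (step 9). The benzene ring of A is bought.

Key step: step 7

Remark: locants C1–C6 in steps 6 and 7 refer to the hexenoate chain (C1 = ester carbon, C6 = OCH2), and the keto enoate is drawn as its keto tautomer. The target has no stereocentre.

## Route

Step 1
Reactants: 1 2,3-dihydroxy-4-methoxybenzaldehyde; 2 ethyl (triphenylphosphoranylidene)acetate
Product: 4 8-hydroxy-7-methoxycoumarin, via cinnamate ester 3 (not isolated)
Conditions: 2 (1.2 equiv), PhNEt2, reflux (about 215 °C), N2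
Reagents that add atoms: none
Why: Wittig olefination by the stabilised ylide gives cinnamate 3, which at this temperature isomerises about its double bond and lactonises through the only hydroxyl ortho to the side chain, the standard one-pot salicylaldehyde-to-coumarin conversion, leaving the other phenol free as the 8-OH.

Step 2
Reactants: 4 8-hydroxy-7-methoxycoumarin; 5 tert-butyl bromoacetate
Product: 6 tert-butyl 2-[(7-methoxy-2-oxo-2H-chromen-8-yl)oxy]acetate
Conditions: K2CO3, DMF, rt
Reagents that add atoms: none
Why: Williamson ether synthesis, in which the crowded 8-phenoxide attacks a primary, carbonyl-activated bromide by SN2, so the steric load that hampers aryl–O coupling matters little, and dry carbonate does not open the lactone.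

Step 3
Reactants: 6 tert-butyl 2-[(7-methoxy-2-oxo-2H-chromen-8-yl)oxy]acetate
Product: 7 2-[(7-methoxy-2-oxo-2H-chromen-8-yl)oxy]acetic acid
Conditions: TFA, CH2Cl2, rt
Reagents that add atoms: none
Why: acidolysis of the tert-butyl ester through the tert-butyl cation frees the acid without the hydroxide that would open the coumarin lactone, and the aryl methyl ether is inert to TFA.

Step 4
Reactants: 7 2-[(7-methoxy-2-oxo-2H-chromen-8-yl)oxy]acetic acid
Product: 8 8-[2-(1H-imidazol-1-yl)-2-oxoethoxy]-7-methoxycoumarin (acyl imidazole of 7)
Conditions: CDI (1.1 equiv), CH2Cl2, rt; brief cold H2O wash, dry, concentrate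
Reagents that add atoms: 1,1'-carbonyldiimidazole O=C(n1ccnc1)n1ccnc1
Why: standard carboxyl activation with carbonyldiimidazole driven by loss of CO2, and the short cold wash removes the free imidazole whose N–H would otherwise quench the carbanion used in step 6.

Step 5
Reactants: 9 methyl but-2-ynoate; 10 benzyl alcohol
Product: 11 methyl (E)-3-(benzyloxy)but-2-enoate (OBn trans to CO2Me, CH3 cis to CO2Me)
Conditions: PMe3 (10 mol %), CH2Cl2, 0 °C to rt
Reagents that add atoms: none
Why: trialkylphosphine-catalysed oxa-Michael addition to an alkynoate, in which the phosphine–ynoate zwitterion deprotonates 10, benzyloxide adds to C3 of a further ynoate and the allenolate is protonated on the side of the smaller oxygen substituent to give the thermodynamically preferred E enol ether, while the absence of acid co-catalyst and heat suppresses the alkyne-to-allene isomerisation that leads to γ-addition.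

Step 6
Reactants: 8 acyl imidazole of 7; 11 methyl (E)-3-(benzyloxy)but-2-enoate
Product: 13 methyl (E)-3-(benzyloxy)-6-[(7-methoxy-2-oxo-2H-chromen-8-yl)oxy]-5-oxohex-2-enoate, via lithium dienolate 12 (not isolated)
Conditions: 11 (2.2 equiv), LiN(i-Pr)2 (2.1 equiv), THF, −78 °C; cannulate slowly into 8 in THF, −78 °C; AcOH quench at −78 °C
Reagents that add atoms: none
Why: vinylogous Claisen acylation, in which the amide base, guided by the ester carbonyl, deprotonates the methyl group cis to it, the 3-alkoxy dienolate 12 reacts with acyl donors at its terminal γ-carbon as is established for 3-alkoxycrotonates, the acyl imidazole far outruns the coumarin lactone as electrophile at −78 °C, slow addition of the dienolate to 8 keeps free carbanion low, and the second equivalent deprotonates the acidic C4–H2 of 13 and so shields the new ketone.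

Step 7
Reactants: 13 methyl (E)-3-(benzyloxy)-6-[(7-methoxy-2-oxo-2H-chromen-8-yl)oxy]-5-oxohex-2-enoate
Product: 16 8-[4-(benzyloxy)-2,6-dihydroxyphenoxy]-7-methoxycoumarin, via 2-pyrone reservoir 14 (not isolated), via cyclohexenedione 15 (not isolated)
Conditions: t-BuOK (3 equiv), THF (0.02 M), 0 °C to 45 °C; then 1 M HCl, rt
Reagents that add atoms: none
Why: Proposed new method: t-BuOK deprotonates 13 mainly at C4, but proton exchange also populates the C6 enolate (C6-H is acidified by the C5 ketone and by the aryloxy oxygen), whose carbon adds to the ester carbonyl C1, held on the same side as the chain by the E C2=C3 bond, and methoxide is expelled in an intramolecular Claisen (Dieckmann-type) acyl substitution. The new C6-C1 bond closes the six-membered carbocycle in a 6-(enolendo)-exo-trig mode to dione 15, which enolises at once to the bis-phenoxide of 16, so that aromatisation makes the closure irreversible and absorbs two equivalents of base. The closest known reaction type is the biomimetic Claisen cyclisation of 3,5-dioxoalkanoates and their 3-enol ethers to phloroglucinols, together with the base-induced recyclisation of 4-alkoxy-2-pyrones to arenes; neither has been shown with an aryloxy group on the nucleophilic carbon. The selectivity needed is C- over O-acylation: closure through the C5 enolate oxygen to 2-pyrone 14 is probably faster, but 14 is only a reservoir, because methoxide reopens it to 13 and because deprotonation of its aryloxymethyl group opens it to a dienyl ketene enolate that closes at carbon, and only the carbocyclic channel ends in an aromatic sink. No stereocentre persists (the labile CH of 15 and the enol ether geometry both vanish on aromatisation), and the benzyl group ends on the oxygen para to the aryloxy group, which leaves two equivalent hydroxyls ortho to it. The lactone of coumarin A is spared by the bulk of tert-butoxide and by dilution, and any lactone opened by methoxide to a Z-cinnamate recloses in the acidic quench.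

Step 8
Reactants: 16 8-[4-(benzyloxy)-2,6-dihydroxyphenoxy]-7-methoxycoumarin
Product: 18 6-(benzyloxy)-2,4-dihydroxy-3-[(7-methoxy-2-oxo-2H-chromen-8-yl)oxy]benzaldehyde, via iminium chloride 17 (not isolated)
Conditions: POCl3 (1.5 equiv), DMF (2 equiv), MeCN, 0 °C to rt; then H2O, 50 °C
Reagents that add atoms: N,N-dimethylformamide CN(C)C=O; water O
Why: Vilsmeier–Haack formylation, in which the chloroiminium ion attacks the phloroglucinol-type ring, by far the most electron-rich arene present, at one of its two free CH positions, which are equivalent by symmetry and lie ortho to one hydroxyl and para to the other, while the iminium group of 17 deactivates the ring against a second attack and is hydrolysed on warming together with any O-formyl ester.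

Step 9
Reactants: 18 6-(benzyloxy)-2,4-dihydroxy-3-[(7-methoxy-2-oxo-2H-chromen-8-yl)oxy]benzaldehyde; 2 ethyl (triphenylphosphoranylidene)acetate
Product: 20 5-(benzyloxy)-7-hydroxy-8-[(7-methoxy-2-oxo-2H-chromen-8-yl)oxy]coumarin, via cinnamate ester 19 (not isolated)
Conditions: 2 (1.5 equiv), PhNEt2, reflux (about 215 °C), N2
Reagents that add atoms: none
Why: Wittig olefination with thermal E-to-Z isomerisation and lactonisation as in step 1, where one of the two oxygens ortho to the side chain is blocked as its benzyl ether, so only the hydroxyl next to the aryloxy carbon can close the ring, which fixes the 8-aryloxy-7-hydroxy-5-benzyloxy pattern.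

Step 10
Reactants: 20 5-(benzyloxy)-7-hydroxy-8-[(7-methoxy-2-oxo-2H-chromen-8-yl)oxy]coumarin
Product: 21 5,7-dihydroxy-8-[(7-methoxy-2-oxo-2H-chromen-8-yl)oxy]coumarin (CNP0305396.0)
Conditions: BCl3 (5 equiv), C6HMe5 (5 equiv), CH2Cl2, −78 °C; then H2O
Reagents that add atoms: none
Why: Lewis-acid debenzylation with a non-basic cation scavenger, in which BCl3 ionises the benzyl–oxygen bond at −78 °C and pentamethylbenzene captures the benzyl cation by Friedel–Crafts alkylation before it can C-benzylate the electron-rich ring, while the aryl methyl ether (no chelating carbonyl next to it), the diaryl ether and both C3=C4 double bonds, which hydrogenolysis would endanger, are left alone.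

## Compound list

1 | 2,3-dihydroxy-4-methoxybenzaldehyde | COc1ccc(C=O)c(O)c1O | starting material
2 | ethyl (triphenylphosphoranylidene)acetate | CCOC(=O)C=P(c1ccccc1)(c1ccccc1)c1ccccc1 | starting material
3 | ethyl (E)-3-(2,3-dihydroxy-4-methoxyphenyl)prop-2-enoate (not isolated) | CCOC(=O)/C=C/c1ccc(OC)c(O)c1O | intermediate
4 | 8-hydroxy-7-methoxycoumarin | COc1ccc2ccc(=O)oc2c1O | intermediate
5 | tert-butyl bromoacetate | CC(C)(C)OC(=O)CBr | starting material
6 | tert-butyl 2-[(7-methoxy-2-oxo-2H-chromen-8-yl)oxy]acetate | COc1ccc2ccc(=O)oc2c1OCC(=O)OC(C)(C)C | intermediate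
7 | 2-[(7-methoxy-2-oxo-2H-chromen-8-yl)oxy]acetic acid | COc1ccc2ccc(=O)oc2c1OCC(=O)O | intermediate
8 | 8-[2-(1H-imidazol-1-yl)-2-oxoethoxy]-7-methoxycoumarin | COc1ccc2ccc(=O)oc2c1OCC(=O)n1ccnc1 | intermediate
9 | methyl but-2-ynoate | CC#CC(=O)OC | starting material
10 | benzyl alcohol | OCc1ccccc1 | starting material
11 | methyl (E)-3-(benzyloxy)but-2-enoate | C/C(OCc1ccccc1)=C\C(=O)OC | intermediate
12 | lithium (1E)-3-(benzyloxy)-1-methoxybuta-1,3-dien-1-olate, OLi cis to C3 (not isolated) | C=C(OCc1ccccc1)/C=C(\[O-])OC.[Li+] | intermediate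
13 | methyl (E)-3-(benzyloxy)-6-[(7-methoxy-2-oxo-2H-chromen-8-yl)oxy]-5-oxohex-2-enoate | COC(=O)/C=C(OCc1ccccc1)\CC(=O)COc1c(OC)ccc2ccc(=O)oc12 | intermediate
14 | 4-(benzyloxy)-6-{[(7-methoxy-2-oxo-2H-chromen-8-yl)oxy]methyl}-2H-pyran-2-one (reversible reservoir, not isolated) | O=c1cc(OCc2ccccc2)cc(COc2c(OC)ccc3ccc(=O)oc23)o1 | intermediate
15 | 8-{[4-(benzyloxy)-2,6-dioxocyclohex-3-en-1-yl]oxy}-7-methoxycoumarin (labile CH, racemic, not isolated) | O=C1C=C(OCc2ccccc2)CC(=O)C1Oc1c(OC)ccc2ccc(=O)oc12 | intermediate
16 | 8-[4-(benzyloxy)-2,6-dihydroxyphenoxy]-7-methoxycoumarin | COc1ccc2ccc(=O)oc2c1Oc1c(O)cc(OCc2ccccc2)cc1O | intermediate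
17 | {6-(benzyloxy)-2,4-dihydroxy-3-[(7-methoxy-2-oxo-2H-chromen-8-yl)oxy]benzylidene}dimethyliminium chloride (not isolated) | C[N+](C)=Cc1c(O)c(Oc2c(OC)ccc3ccc(=O)oc23)c(O)cc1OCc1ccccc1.[Cl-] | intermediate
18 | 6-(benzyloxy)-2,4-dihydroxy-3-[(7-methoxy-2-oxo-2H-chromen-8-yl)oxy]benzaldehyde | COc1ccc2ccc(=O)oc2c1Oc1c(O)cc(OCc2ccccc2)c(C=O)c1O | intermediate
19 | ethyl (E)-3-{6-(benzyloxy)-2,4-dihydroxy-3-[(7-methoxy-2-oxo-2H-chromen-8-yl)oxy]phenyl}prop-2-enoate (not isolated) | CCOC(=O)/C=C/c1c(O)c(Oc2c(OC)ccc3ccc(=O)oc23)c(O)cc1OCc1ccccc1 | intermediate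
20 | 5-(benzyloxy)-7-hydroxy-8-[(7-methoxy-2-oxo-2H-chromen-8-yl)oxy]coumarin | COc1ccc2ccc(=O)oc2c1Oc1c(O)cc(OCc3ccccc3)c2ccc(=O)oc12 | intermediate
21 | 5,7-dihydroxy-8-[(7-methoxy-2-oxo-2H-chromen-8-yl)oxy]coumarin (CNP0305396.0) | COc1ccc2ccc(=O)oc2c1Oc1c(O)cc(O)c2ccc(=O)oc12 | target

## Step count

- Total step count: 10.
- Longest linear sequence: 9 steps (steps 1–4 and 6–10, from 1 to 21). Step 5 is a one-step branch.

## Steps most likely to fail

**1. Step 7 (carries the label).**
- What may go wrong:
  - The closure may stay at oxygen if the O-acylation does not revert.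
  - Liberated methoxide may exchange the benzyl enol ether by addition–elimination, or may open the lactone of coumarin A.
  - Chain enolates may add intermolecularly to the C3=C4 bond of coumarin A.
  - Aryloxide may be lost from the α-aryloxy ketone.
- Fallback (known chemistry): it sets out from phenol 4 and comes back at 16, replacing steps 2 to 7 by a classical aryl–O coupling.
  - Purchased 5-(benzyloxy)benzene-1,3-diol F1 is protected with MOMCl and i-Pr2NEt as 1-(benzyloxy)-3,5-bis(methoxymethoxy)benzene F2.
  - Directed ortho-lithiation with n-BuLi in THF at 0 °C, at the position between the two acetal oxygens, gives [4-(benzyloxy)-2,6-bis(methoxymethoxy)phenyl]lithium F3.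
  - An I2 quench gives 5-(benzyloxy)-2-iodo-1,3-bis(methoxymethoxy)benzene F4.
  - Ullmann ether synthesis of 4 with F4 (CuI, picolinic acid, K3PO4, DMSO, 100 °C) should give 8-[4-(benzyloxy)-2,6-bis(methoxymethoxy)phenoxy]-7-methoxycoumarin F5. The coupling is expected to be slow because both partners are di-ortho-substituted.
  - HCl in MeOH removes the two acetals to give 16.

**2. Step 6.**
- What may go wrong:
  - Poor site selectivity of the dienolate (α- versus γ-acylation).
  - Proton transfer from the α-CH2 of the acyl imidazole in place of addition.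
  - 1,2- or 1,4-addition of the carbanion to coumarin A.
- Fallback: it sets out from 7 and 11 and comes back at 13, replacing the basic carbanion by a neutral silyl nucleophile (vinylogous Mukaiyama-type acylation).
  - Acid 7 is converted with (COCl)2 and catalytic DMF into 2-[(7-methoxy-2-oxo-2H-chromen-8-yl)oxy]acetyl chloride F6.
  - Ester 11 is deprotonated to 12 and silylated with Me3SiCl to give {[(1Z)-3-(benzyloxy)-1-methoxybuta-1,3-dien-1-yl]oxy}trimethylsilane F7.
  - The two are combined in CH2Cl2 from −78 °C to rt. Silyl dienolates of this 1,3-dioxygenated type are known to be acylated by acid chlorides at the terminal carbon, and the coumarin never meets a strong base.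

**3. Step 9.**
- What may go wrong:
  - Proton transfer from the vinylogously acidic 4-OH to the ylide, which deactivates both partners.
  - Slow olefination of the di-ortho-substituted aldehyde.
  - Thermal degradation during the long heating that the E-to-Z isomerisation needs.
- Fallback: it sets out from 18 and comes back at 20 by a Knoevenagel route that gives the cis-disposed acyl group directly.
  - Condensation of 18 with Meldrum's acid (catalytic piperidinium acetate, EtOH, reflux) with in situ lactonisation should give 5-(benzyloxy)-7-hydroxy-8-[(7-methoxy-2-oxo-2H-chromen-8-yl)oxy]-2-oxo-2H-chromene-3-carboxylic acid F8.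
  - Protodecarboxylation (catalytic Ag2CO3, AcOH, DMSO, 120 °C) gives 20.

## Further compounds

F1 | step 7 | 5-(benzyloxy)benzene-1,3-diol (purchased) | Oc1cc(O)cc(OCc2ccccc2)c1
F2 | step 7 | 1-(benzyloxy)-3,5-bis(methoxymethoxy)benzene | COCOc1cc(OCOC)cc(OCc2ccccc2)c1
F3 | step 7 | [4-(benzyloxy)-2,6-bis(methoxymethoxy)phenyl]lithium | [Li]c1c(OCOC)cc(OCc2ccccc2)cc1OCOC
F4 | step 7 | 5-(benzyloxy)-2-iodo-1,3-bis(methoxymethoxy)benzene | COCOc1cc(OCc2ccccc2)cc(OCOC)c1I
F5 | step 7 | 8-[4-(benzyloxy)-2,6-bis(methoxymethoxy)phenoxy]-7-methoxycoumarin | COCOc1cc(OCc2ccccc2)cc(OCOC)c1Oc1c(OC)ccc2ccc(=O)oc12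
F6 | step 6 | 2-[(7-methoxy-2-oxo-2H-chromen-8-yl)oxy]acetyl chloride | COc1ccc2ccc(=O)oc2c1OCC(=O)Cl
F7 | step 6 | {[(1Z)-3-(benzyloxy)-1-methoxybuta-1,3-dien-1-yl]oxy}trimethylsilane | C=C(OCc1ccccc1)/C=C(\O[Si](C)(C)C)OC
F8 | step 9 | 5-(benzyloxy)-7-hydroxy-8-[(7-methoxy-2-oxo-2H-chromen-8-yl)oxy]-2-oxo-2H-chromene-3-carboxylic acid | COc1ccc2ccc(=O)oc2c1Oc1c(O)cc(OCc3ccccc3)c2cc(C(=O)O)c(=O)oc12
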